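If the rate were proportional to the starting material, as in a first-order decay with one time constant, then the ochre and green runs, which have the same catalyst charge, must show first readings in the ratio of their starting charges, 0.500. The readings give 0.638.

| flask | starting material | free catalyst | time |
|---|---|---|---|
| green | 80.0 mM | 2.40 mM |  |
| teal | 80.0 mM | 1.20 mM |  |
| ochre | 40.0 mM | 2.40 mM |  |
| grey | 26.0 mM | 1.20 mM | 40 min |

| green run: time / min | green run: [product] / mM | teal run: time / min | teal run: [product] / mM | ochre run: time / min | ochre run: [product] / mM |
|---|---|---|---|---|---|
| 3.0 | 10.75 | 3.0 | 4.95 | 3.0 | 6.86 |
| 9.2 | 25.13 | 9.2 | 13.31 | 9.2 | 15.70 |
| 18 | 35.52 | 18 | 19.90 | 18 | 21.43 |
| 28 | 40.36 | 28 | 23.14 | 28 | 23.67 |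
| 40 | 42.48 | 40 | 25.38 | 40 | 24.39 |

(standard deviation of a reading: 0.2 mM)

- order of the initial rate in [free catalyst], near the charge of the green run, the rate being that where two percent of its starting material are product
- order of the initial rate in [starting material], near the charge of the green run, the rate being that where two percent of its starting material are product (one fixed amount of product, the same in the runs compared)
- product in the grey run at 40 min, as a share of the starting material charged

- Overall: starting material -> product, with free catalyst as catalyst.
- Constant volume, constant temperature.
- A reading of a species includes what of it is bound.
- An order is taken over about fifteen percent of the charge, up and down.

We suppose, as our own reckoning, that the catalyst must hold starting material to work, and that held catalyst takes no more: saturation. Let s be the starting material as a fraction of the green charge, and h the fraction at which half the catalyst is held. The rate then goes as s/(h+s). Setting the ochre-to-green ratio of that expression equal to the reading, and treating the first readings as initial rates, gives h = 1.31. So by this reckoning, at the start of the green run, 0.567 of the catalyst is free. This free share, h/(h+s), is the part of the catalyst charge not holding starting material at the start, and under our supposition it is also the local order in starting material, because differentiating the logarithm of s/(h+s) gives exactly h/(h+s). For the catalyst order we use the teal and green first readings, whose catalyst charges differ by the factor 2.00. They give 1.12, which carries the scatter of those readings.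

The forecast gives a catalyst order of 1.13 (0.98 to 1.3), a starting-material order of 0.56 (0.4 to 0.72), and 40% (34% to 47%) for the grey run. On the starting material it says “This suggests saturation”, as we do, with 0.56 against our 0.567.

The simulation gives a catalyst order of 1.0, a starting-material order of 0.57, and 44.2% for the grey run.

free catalyst + starting material ⇌ catalyst-substrate complex, settled at all times (10.80 L mol⁻¹); catalyst-substrate complex → product + free catalyst (3.738 min⁻¹); starting material → decomposed substrate (0.04242 min⁻¹); free catalyst + starting material → spent catalyst + starting material (1.116 L mol⁻¹ min⁻¹) Where equal amounts of product have been made, the ochre rate is 0.63 of the green rate. The teal run has the green charge of starting material, so its reckoned free share at the start is 0.567. The grey run has the same catalyst charge as the teal run, but at its charge the reckoned free share at the start is higher, 0.801, so by this reckoning its starting rate per unit of starting material is 1.41 times that of the teal run. At 40 min the grey run has turned 44.2% of its charge into product, and the reading of the teal run stands at 31.7% of its charge.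

(The readings were generated by integration for substances that don't exist; noise was put on by code.)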